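## Structural features

The target (22) is a triaryl diether without any stereocentre. Three benzene rings are joined in a row by two oxygen atoms: ring A C1–O–ring B C1 and ring B C2–O–ring C C1. Ring A is a 4-allyl-2-methoxyphenyl group, and ring C carries the free hydroxyl on C2, a methoxy group on C3 and an allyl group on C5. Ring B carries aryloxy groups on C1 and C2, a methoxy group on C3 and an allyl group on C5. The fragile groups are the three terminal allyl groups, which move into conjugation under strong base or metal hydrides and exclude hydrogenolysis and electrophilic halogen, and the electron-rich free phenol of ring C. The real difficulty is ring B: three contiguous oxygens that each need a different substituent, with the C2 oxygen flanked on both sides, so the ring B C2–O–ring C bond is a crowded diaryl ether. The key step uses exactly this ring B pattern: C1, C2 and C3 with their oxygens map onto the carbonyl carbon and the two alkoxy carbons of a squarate-derived cyclobutenone, and C4–C5–C6 onto its CH carbon and a 1,1-disubstituted alkene that already carries the C5 allyl group.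

## Logic of the disconnections

22 is traced to 21 by cutting the acetal O–CH2 bond on the ring C C2 oxygen. This oxygen must be masked during the copper coupling and the Grignard step, where a free ortho phenol would compete or be deprotonated. The forward step must release it with mild acid that leaves three allyl groups and two diaryl ethers alone.

21 is traced to 20 and two equivalents of 5 by cutting the two ArCH2–CH=CH2 bonds on rings A and C, and 20 through 19 to 18. Formyl groups are chosen as allyl precursors because one of them activates ring A for nucleophilic aromatic substitution, the other makes the ring C building block a commercial compound, and both are converted in the same three operations. The forward steps must brominate under neutral conditions (acetal) and couple without moving any double bond.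

18 is cut at the ring B C2–O–ring C C1 bond on the ring C side, giving 15 and 17. Ring B keeps the oxygen it received from the squarate, and 17 comes in one step from 16. The demand is a copper-mediated C–O coupling between a doubly ortho-substituted phenol and an ortho-substituted iodide.

15 is traced to 14 by restoring the methyl group on the ring B C2 oxygen. The two squarate oxygens arrive as identical methoxy groups, so the forward step must cleave only the one flanked by two oxygens and leave the ring B C3 and ring A methoxy groups.

14 is cut at the ring A C1–O bond into 12 and 13. The para formyl group of 13 makes this a plain addition–elimination. The base must be too weak to isomerise the allyl group of 12.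

12 is cut at ring B C4–C5 and C6–C1 (key disconnection) into 3 and 8, passing through 9, 10 and 11. This removes the whole arene and leaves a four-membered ring and an acyclic stannane. The forward step needs C–C coupling at the unsubstituted carbon of 3 and a clean ring expansion.

3 is traced to 2 (C–Cl to C–OH) and 2 to 1 (C–OH to C=O). The symmetry of 1 makes the reduction regiochemically trivial. Both steps must avoid acid, which would cause loss of methanol; for that reason 3 is made under neutral conditions and used without storage.

8 is traced through 7 to 6 (C–Sn, C–Li, C–Br) and 6 to 4 and 5 by cutting the C3–C4 bond of the diene. The demand is that 7 is trapped before it can abstract the doubly allylic hydrogen.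

## Other disconnections considered

Alternative 1: Both ether bonds are cut next to formyl-activated carbons, ring A C1–O and ring B C2–O. In the forward direction the phenoxide of 4-fluoro-3-hydroxy-5-methoxybenzaldehyde A2 would displace fluoride from 13, and the fluoride that remains on ring B would then be displaced by the phenoxide of 5-allyl-3-methoxy-2-(methoxymethoxy)phenol A3, giving the dialdehyde A1 in one flask.
- In its favour: two C–O bonds in one operation, no transition metal and no tin; the ring B building block A2 is bought with its oxygens already differentiated, so no selective demethylation is needed; the crowded ring B C2–O bond is made by addition–elimination and not by a copper coupling. On these points and on step count this alternative is the better of the two.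
- Against it: the second fluoride is flanked by an aryloxy and a methoxy group and is attacked by a phenoxide that itself carries an ortho acetal, so the substitution would be slow. At the temperature this needs, the ring A ether, which is also para to a formyl group, could exchange its aryloxide. A3 needs its own multistep preparation.
- Comparison: both plans use the same formyl-to-allyl sequence twice, which is an equal point. The alternative makes no ring, whereas the chosen plan builds ring B with the C5 allyl group in place and pays for it with a selective demethylation and a copper coupling.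

Alternative 2: The ring A O–ring B C1 bond is cut and ring B C2 is given an iodine handle. In the forward direction fluoride would unmask 5-allyl-3-methoxybenzyne A6 from 5-allyl-3-methoxy-2-(trimethylsilyl)phenyl trifluoromethanesulfonate A5. Potassium 4-allyl-2-methoxyphenoxide A7 would add at C1 of A6, and the C2 aryl anion would take iodine from tridecafluoro-1-iodohexane A8, giving A4.
- In its favour: ring A enters as the commercial phenol behind A7 with its allyl group, so no formyl-to-allyl conversion is needed on that ring, a point on which it is better than the chosen plan. The methoxy group polarises A6 so that the nucleophile should add at C1. C2 emerges as a halide, so no demethylation is required.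
- Against it: A5 needs a multistep synthesis of about the same length as the way to 3 and 8. Protonation of the aryl anion would compete with iodine transfer from A8. The later coupling of A4 with A3 would take place at an electron-rich iodide flanked on both sides, where oxidative addition is harder than in the chosen plan, in which the hindered partner is the phenol and the iodide is activated by a formyl group.
- Comparison: regiocontrol is comparable (aryne polarisation here, connectivity in the chosen plan), which is an equal point. Step economy would be similar once A5 and A3 are counted. The last C–O bond carries more risk in the alternative.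

Alternative 3: Ring A is cut at C1–C2 and C5–C6. In the forward direction methyl 3-bromo-2-oxo-2H-pyran-5-carboxylate A10 and 5-allyl-1-(ethynyloxy)-3-methoxy-2-(methoxymethoxy)benzene A11 would undergo an inverse-demand Diels–Alder addition and decarboxylative aromatisation to A9.
- In its favour: the key step is thermal and metal-free, which is better than a tin-based coupling. Polarity matching between A10 and A11 should fix the bromine ortho and the ester para to the aryloxy group. The ring A–O–ring B bond is carried in the ynol ether A11, so it needs no arylation step. Like the chosen plan it closes one ring by forming two bonds, an equal point.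
- Against it: it builds the simplest ring, which can be bought, and leaves the real problem, ring B with three different oxygens, to the preparation of A11. After the cycloaddition the bromide of A9 must become a methoxy group, the ester an allyl group, the acetal must be removed and ring C attached.
- Comparison: the alternative invests its ring construction where the structure is easy and would be clearly longer. The chosen plan invests it in ring B, where the substitution pattern is hard to reach by substitution chemistry.

Key step: step 5

Remark on the chemistry: 2, 3 and 9 are racemic; their single stereocentre is erased when ring B aromatises, so no stereocontrol is needed. Compounds 1, 4, 5, 13 and 16 are taken as purchased.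

## Route

Step 1
Reactants: 1 dimethyl squarate (3,4-dimethoxycyclobut-3-ene-1,2-dione)
Product: 2 4-hydroxy-2,3-dimethoxycyclobut-2-en-1-one (racemic)
Conditions: LiAlH(OtBu)3 (1.05 equiv), THF, −78 → −20 °C; pH 7 phosphate buffer
Reagents that add atoms: none
Why: The hindered hydride should add once to one of the two equivalent ketone carbonyls (1,2-reduction); the resulting alkoxide is a vinylogous ester that resists a second reduction at low temperature, and the buffered work-up avoids the acid-induced loss of methanol.

Step 2
Reactants: 2 4-hydroxy-2,3-dimethoxycyclobut-2-en-1-one
Product: 3 4-chloro-2,3-dimethoxycyclobut-2-en-1-one (racemic)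
Conditions: 1-chloro-N,N,2-trimethylprop-1-en-1-amine (1.1 equiv), CH2Cl2, 0 °C → rt; used crude
Reagents that add atoms: 1-chloro-N,N,2-trimethylprop-1-en-1-amine, CC(C)=C(Cl)N(C)C
Why: Deoxychlorination with an α-chloroenamine proceeds through an alkoxyiminium chloride under neutral conditions, so no acid is present to cleave the methoxy groups; if some chloride ends up at C2 by allylic transposition, both isomers should ionise to the same oxocyclobutenyl palladium species in step 5.

Step 3
Reactants: 4 2,3-dibromoprop-1-ene; 5 vinylmagnesium bromide
Product: 6 2-bromopenta-1,4-diene
Conditions: CuI (5 mol%), THF, −10 → 0 °C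
Reagents that add atoms: none
Why: Copper-catalysed allylic substitution of the allylic bromide by the vinyl Grignard reagent; direct and transposed attack give the same product and the vinylic C–Br bond is inert under these conditions.

Step 4
Reactants: 6 2-bromopenta-1,4-diene
Product: 8 tributyl(penta-1,4-dien-2-yl)stannane, via penta-1,4-dien-2-yllithium 7 (not isolated)
Conditions: t-BuLi (2.0 equiv), Et2O, −78 °C; Bu3SnCl, −78 °C → rt
Reagents that add atoms: tributyltin chloride, CCCC[Sn](Cl)(CCCC)CCCC
Why: Bromine–lithium exchange on the alkenyl bromide followed by electrophilic stannylation; at −78 °C the exchange and the trapping should be faster than proton transfer from the doubly allylic CH2.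

Step 5
Reactants: 3 4-chloro-2,3-dimethoxycyclobut-2-en-1-one; 8 tributyl(penta-1,4-dien-2-yl)stannane
Product: 12 5-allyl-2,3-dimethoxyphenol, via 2,3-dimethoxy-4-(penta-1,4-dien-2-yl)cyclobut-2-en-1-one 9 (not isolated), via (3E)-2,3-dimethoxy-5-methylideneocta-1,3,7-trien-1-one 10 (not isolated), via 2,3-dimethoxy-5-(prop-2-en-1-yl)cyclohexa-2,4-dien-1-one 11 (not isolated)
Conditions: Pd2(dba)3 (2.5 mol%), tri(2-furyl)phosphine (10 mol%), dioxane, 50 °C, then 100 °C; aq. KF work-up
Reagents that add atoms: none
Why: Zerovalent palladium inserts into the allylic, α-keto C–Cl bond of 3 to give an oxocyclobutenyl palladium chloride, the alkenyl group of 8 is transferred from tin (Stille coupling), and reductive elimination at the unsubstituted terminus forms the ring B C4–C5 bond in 9. On heating, 9 undergoes reversible conrotatory 4π ring opening; the isomer with the dienyl group turned outward can only reclose, whereas the inward isomer 10 undergoes thermal disrotatory 6π electrocyclisation between the ketene carbon and the terminal CH2 (C6–C1 bond), closing ring B as dienone 11, which tautomerises to 12. The closest known reaction type is the palladium-catalysed coupling of 4-chlorocyclobutenones with alkenylstannanes followed by ring expansion to a phenol. No stereocentre is created, and the stereocentre of racemic 3 and 9 disappears on aromatisation. The selectivity needed is bond formation at C4 and not at the methoxy-bearing C2 of the η3 intermediate; the lower substitution of C4 and the retention of the tetrasubstituted dimethoxy enone should secure it. The remote allyl alkene carries no tin and cannot enter the 6π array, so it stays a spectator. Connectivity then fixes the pattern: the ketene carbon becomes C1 with the hydroxyl, the two squarate carbons become C2 and C3 with their methoxy groups, and the stannylated carbon becomes C5 with the allyl group.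

Step 6
Reactants: 12 5-allyl-2,3-dimethoxyphenol; 13 4-fluoro-3-methoxybenzaldehyde
Product: 14 4-(5-allyl-2,3-dimethoxyphenoxy)-3-methoxybenzaldehyde
Conditions: K2CO3 (2 equiv), DMF, 100 °C
Reagents that add atoms: none
Why: Nucleophilic aromatic substitution: the phenoxide adds para to the formyl group, and the Meisenheimer intermediate loses fluoride; carbonate is far too weak a base to move the allyl double bond.

Step 7
Reactants: 14 4-(5-allyl-2,3-dimethoxyphenoxy)-3-methoxybenzaldehyde
Product: 15 4-(5-allyl-2-hydroxy-3-methoxyphenoxy)-3-methoxybenzaldehyde
Conditions: BCl3 (2.2 equiv), CH2Cl2, −78 → 0 °C; then H2O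
Reagents that add atoms: none
Why: Lewis acid ether cleavage: the ring B C2 methoxy group is twisted out of conjugation between two ortho oxygens, so it is the most basic and can chelate boron, and chloride then attacks its methyl group; the first equivalent of BCl3 sits on the formyl group and deactivates ring A, and the low temperature should spare the in-plane methoxy groups and the alkene.

Step 8
Reactants: 16 5-iodovanillin (4-hydroxy-3-iodo-5-methoxybenzaldehyde)
Product: 17 3-iodo-5-methoxy-4-(methoxymethoxy)benzaldehyde
Conditions: MOMCl (1.3 equiv), iPr2NEt, CH2Cl2, 0 °C → rt
Reagents that add atoms: chloromethyl methyl ether, COCCl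
Why: O-alkylation of the phenol as its methoxymethyl acetal, so that in step 9 only the phenol of 15 can act as the nucleophile.

Step 9
Reactants: 15 4-(5-allyl-2-hydroxy-3-methoxyphenoxy)-3-methoxybenzaldehyde; 17 3-iodo-5-methoxy-4-(methoxymethoxy)benzaldehyde
Product: 18 3-[4-allyl-2-(4-formyl-2-methoxyphenoxy)-6-methoxyphenoxy]-5-methoxy-4-(methoxymethoxy)benzaldehyde
Conditions: CuI (10 mol%), picolinic acid (20 mol%), K3PO4 (2 equiv), DMSO, 85 °C
Reagents that add atoms: none
Why: Ullmann diaryl ether coupling: the copper phenoxide of 15 adds oxidatively to the C–I bond of 17 and reductive elimination forms the ring B C2–O–ring C bond; the picolinate ligand is suited to ortho-substituted partners, the meta formyl group makes the iodide more reactive, and phosphate should not isomerise the allyl group.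

Step 10
Reactants: 18 the dialdehyde from step 9
Product: 19 [3-[4-allyl-2-[4-(hydroxymethyl)-2-methoxyphenoxy]-6-methoxyphenoxy]-5-methoxy-4-(methoxymethoxy)phenyl]methanol (the bis-benzylic diol)
Conditions: NaBH4, MeOH/THF, 0 °C
Reagents that add atoms: none
Why: Borohydride 1,2-reduction of both aryl aldehydes; no other group in 18 is reducible under these conditions.

Step 11
Reactants: 19 the bis-benzylic diol
Product: 20 5-allyl-1-[4-(bromomethyl)-2-methoxyphenoxy]-2-[5-(bromomethyl)-3-methoxy-2-(methoxymethoxy)phenoxy]-3-methoxybenzene
Conditions: CBr4, PPh3, CH2Cl2, 0 °C; used directly
Reagents that add atoms: carbon tetrabromide, BrC(Br)(Br)Br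
Why: Appel bromination of both benzylic alcohols under neutral conditions, so that the acetal survives; the alkene does not react with the bromophosphonium reagent.

Step 12
Reactants: 20 the bis(bromomethyl) compound; 5 vinylmagnesium bromide (3 equiv)
Product: 21 5-allyl-1-(4-allyl-2-methoxyphenoxy)-2-[5-allyl-3-methoxy-2-(methoxymethoxy)phenoxy]-3-methoxybenzene
Conditions: CuI (10 mol%), THF, −20 → 0 °C
Reagents that add atoms: none
Why: Copper-catalysed cross-coupling of both benzylic bromides with the vinyl Grignard reagent forms the two ArCH2–CH=CH2 bonds in one operation; neither a strong base nor a metal hydride is present to shift the new double bonds.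

Step 13
Reactants: 21 the methoxymethyl ether of the target
Product: 22 4-allyl-2-[4-allyl-2-(4-allyl-2-methoxyphenoxy)-6-methoxyphenoxy]-6-methoxyphenol (CNP0153774.0)
Conditions: HCl (cat.), MeOH, 45 °C
Reagents that add atoms: none
Why: Acid-catalysed methanolysis of the aryl methoxymethyl acetal releases the ring C phenol; allyl groups, methyl ethers and diaryl ethers are stable to dilute HCl in methanol.

## Compound list

1 | dimethyl squarate (3,4-dimethoxycyclobut-3-ene-1,2-dione) | COC1=C(OC)C(=O)C1=O | starting material
2 | 4-hydroxy-2,3-dimethoxycyclobut-2-en-1-one (racemic) | COC1=C(OC)C(O)C1=O | intermediate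
3 | 4-chloro-2,3-dimethoxycyclobut-2-en-1-one (racemic) | COC1=C(OC)C(Cl)C1=O | intermediate
4 | 2,3-dibromoprop-1-ene | C=C(Br)CBr | starting material
5 | vinylmagnesium bromide | C=C[Mg]Br | starting material
6 | 2-bromopenta-1,4-diene | C=CCC(Br)=C | intermediate
7 | penta-1,4-dien-2-yllithium | [Li]C(=C)CC=C | intermediate (not isolated)
8 | tributyl(penta-1,4-dien-2-yl)stannane | C=CCC(=C)[Sn](CCCC)(CCCC)CCCC | intermediate
9 | 2,3-dimethoxy-4-(penta-1,4-dien-2-yl)cyclobut-2-en-1-one (racemic) | COC1=C(OC)C(C(=C)CC=C)C1=O | intermediate (not isolated)
10 | (3E)-2,3-dimethoxy-5-methylideneocta-1,3,7-trien-1-one | O=C=C(OC)\C(OC)=C/C(=C)CC=C | intermediate (not isolated)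
11 | 2,3-dimethoxy-5-(prop-2-en-1-yl)cyclohexa-2,4-dien-1-one | COC1=C(OC)C=C(CC=C)CC1=O | intermediate (not isolated)
12 | 5-allyl-2,3-dimethoxyphenol | C=CCc1cc(O)c(OC)c(OC)c1 | intermediate
13 | 4-fluoro-3-methoxybenzaldehyde | COc1cc(C=O)ccc1F | starting material
14 | 4-(5-allyl-2,3-dimethoxyphenoxy)-3-methoxybenzaldehyde | C=CCc1cc(Oc2ccc(C=O)cc2OC)c(OC)c(OC)c1 | intermediate
15 | 4-(5-allyl-2-hydroxy-3-methoxyphenoxy)-3-methoxybenzaldehyde | C=CCc1cc(Oc2ccc(C=O)cc2OC)c(O)c(OC)c1 | intermediate
16 | 5-iodovanillin (4-hydroxy-3-iodo-5-methoxybenzaldehyde) | COc1cc(C=O)cc(I)c1O | starting material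
17 | 3-iodo-5-methoxy-4-(methoxymethoxy)benzaldehyde | COCOc1c(I)cc(C=O)cc1OC | intermediate
18 | 3-[4-allyl-2-(4-formyl-2-methoxyphenoxy)-6-methoxyphenoxy]-5-methoxy-4-(methoxymethoxy)benzaldehyde | C=CCc1cc(Oc2ccc(C=O)cc2OC)c(Oc2cc(C=O)cc(OC)c2OCOC)c(OC)c1 | intermediate
19 | [3-[4-allyl-2-[4-(hydroxymethyl)-2-methoxyphenoxy]-6-methoxyphenoxy]-5-methoxy-4-(methoxymethoxy)phenyl]methanol | C=CCc1cc(Oc2ccc(CO)cc2OC)c(Oc2cc(CO)cc(OC)c2OCOC)c(OC)c1 | intermediate
20 | 5-allyl-1-[4-(bromomethyl)-2-methoxyphenoxy]-2-[5-(bromomethyl)-3-methoxy-2-(methoxymethoxy)phenoxy]-3-methoxybenzene | C=CCc1cc(Oc2ccc(CBr)cc2OC)c(Oc2cc(CBr)cc(OC)c2OCOC)c(OC)c1 | intermediate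
21 | 5-allyl-1-(4-allyl-2-methoxyphenoxy)-2-[5-allyl-3-methoxy-2-(methoxymethoxy)phenoxy]-3-methoxybenzene | C=CCc1ccc(Oc2cc(CC=C)cc(OC)c2Oc2cc(CC=C)cc(OC)c2OCOC)c(OC)c1 | intermediate
22 | 4-allyl-2-[4-allyl-2-(4-allyl-2-methoxyphenoxy)-6-methoxyphenoxy]-6-methoxyphenol | C=CCc1ccc(Oc2cc(CC=C)cc(OC)c2Oc2cc(CC=C)cc(OC)c2O)c(OC)c1 | target

## Step count and least certain steps

Total: 13 steps. Longest linear sequence: 10 steps (steps 1, 2, 5, 6, 7, 9, 10, 11, 12, 13; the branch through steps 3 and 4 is equally long). After the key step there are seven steps in line and one side step.

Step 5 (key step). The most likely failure is slow tin-to-palladium transfer of the α-branched alkenyl group, so that ionisation or thermal ring opening of the doubly alkoxy-activated chloride outruns the coupling. Reductive elimination at the methoxy-bearing terminus of the oxocyclobutenyl palladium would lead into a regioisomeric phenol series, and the ketene could be captured by adventitious water before it cyclises. The fallback buys the ring B oxygen pattern and does not build it; it sets out from 16 and returns to the route at 12. Methylation of 16 (MeI, K2CO3, acetone) should give 3-iodo-4,5-dimethoxybenzaldehyde F1, and NaBH4 reduction should give (3-iodo-4,5-dimethoxyphenyl)methanol F2. CBr4/PPh3 should then give 5-(bromomethyl)-1-iodo-2,3-dimethoxybenzene F3, and CuI-catalysed coupling with 5 at 0 °C should give 5-allyl-1-iodo-2,3-dimethoxybenzene F4. Iodine–magnesium exchange with iPrMgCl·LiCl, trapping with B(OMe)3 and hydrolysis should give (5-allyl-2,3-dimethoxyphenyl)boronic acid F5, which oxidation with H2O2/NaOH should convert into 12.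

Step 2. The process to fear is allylic transposition of the activated oxygen or of chloride to C2, followed by loss of methanol and collapse to a cyclobutenedione, either during the reaction or on contact with moisture. The fallback avoids any carbon–halogen bond; it sets out from 2 and returns at 12. Methyl chloroformate and pyridine should give 2,3-dimethoxy-4-oxocyclobut-2-en-1-yl methyl carbonate F6. Zerovalent palladium (Pd2(dba)3, tri(2-furyl)phosphine) should ionise it with loss of carbon dioxide. The methoxide so formed assists tin-to-palladium transfer from 8 (allylic carbonate variant of the Stille coupling), and heating should carry 9 through to 12.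

Step 4. Proton transfer from the doubly allylic CH2 to the alkenyllithium, with isomerisation to a pentadienyl anion, and Wurtz-type coupling with tert-butyl bromide could erode the reagent. The fallback replaces the anionic route by catalysis; it sets out from 6 and returns at 8. Pd(PPh3)4-catalysed stannylation of 6 with hexabutylditin in toluene at 80 °C (oxidative addition of zerovalent palladium, Sn–Sn transmetalation, reductive elimination) should give 8 without any new intermediate.

Step 7. Competing cleavage of the ring A methoxy or the ring B C3 methoxy group, or double demethylation, would lower selectivity. The fallback moves the demethylation to the stage where the free hydroxyl directs it; it sets out from 12 and returns at 15. BCl3 binds the C1 hydroxyl of 12 as an aryloxyboron dichloride that chelates and cleaves the neighbouring C2 methoxy group, giving 5-allyl-3-methoxybenzene-1,2-diol F7. Reaction of this catechol with one equivalent of 13 (K2CO3, DMF, 100 °C) should arylate the less hindered C1 oxygen. Any C2-aryl isomer can be funnelled to the less crowded 15 by Smiles-type O-to-O aryl migration through a spiro Meisenheimer intermediate. This regioselectivity is the weak point of the fallback.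

Step 9. C–O bond formation between a phenol flanked by two ortho oxygens and an ortho-substituted iodide may be slow, so that protodeiodination of 17 or base-induced migration of the allyl double bond competes. A further risk is base-mediated Smiles-type migration of the formyl-activated ring A from the C1 oxygen to the C2 phenoxide of 15. The less hindered C1 phenoxide so formed would couple faster, so even a small equilibrium share could leak into a regioisomeric ether. The fallback changes the metal and the elementary step that forms the bond, and its non-polar solvent should also slow that migration; it sets out from 15 and returns at 18. 5-Bromovanillin F8 is protected with MOMCl/iPr2NEt to 3-bromo-5-methoxy-4-(methoxymethoxy)benzaldehyde F9. This is coupled with 15 by palladium-catalysed etherification (Pd(OAc)2, tBuXPhos, K3PO4, toluene, 100 °C), in which the bulky biarylphosphine drives C–O reductive elimination from divalent palladium.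

Step 12. Wurtz-type homocoupling and ionisation of the electron-rich benzylic bromides before coupling are the likely losses. The fallback forms the C–C bonds by carbonyl addition; it sets out from 18, bypasses 19 and 20, and returns at 21. Addition of 5 to both formyl groups should give the bis(allylic alcohol) 1-[4-[5-allyl-2-[5-(1-hydroxyprop-2-en-1-yl)-3-methoxy-2-(methoxymethoxy)phenoxy]-3-methoxyphenoxy]-3-methoxyphenyl]prop-2-en-1-ol F10 as a mixture of diastereomers. Methyl chloroformate and pyridine should convert it into the bis(methyl carbonate) F11. Tsuji–Trost-type formate reduction (Pd(OAc)2, PBu3, HCO2NH4, THF) should then deliver hydride to the more substituted, benzylic terminus of each π-allyl palladium and so give the terminal alkenes of 21.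

## Further compounds

F1 | step 5 | 3-iodo-4,5-dimethoxybenzaldehyde | COc1cc(C=O)cc(I)c1OC
F2 | step 5 | (3-iodo-4,5-dimethoxyphenyl)methanol | COc1cc(CO)cc(I)c1OC
F3 | step 5 | 5-(bromomethyl)-1-iodo-2,3-dimethoxybenzene | COc1cc(CBr)cc(I)c1OC
F4 | step 5 | 5-allyl-1-iodo-2,3-dimethoxybenzene | C=CCc1cc(I)c(OC)c(OC)c1
F5 | step 5 | (5-allyl-2,3-dimethoxyphenyl)boronic acid | C=CCc1cc(B(O)O)c(OC)c(OC)c1
F6 | step 2 | 2,3-dimethoxy-4-oxocyclobut-2-en-1-yl methyl carbonate (racemic) | COC(=O)OC1C(OC)=C(OC)C1=O
F0 | step 4 | none | none
F7 | step 7 | 5-allyl-3-methoxybenzene-1,2-diol | C=CCc1cc(O)c(O)c(OC)c1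
F8 | step 9 | 5-bromovanillin (3-bromo-4-hydroxy-5-methoxybenzaldehyde) | COc1cc(C=O)cc(Br)c1O
F9 | step 9 | 3-bromo-5-methoxy-4-(methoxymethoxy)benzaldehyde | COCOc1c(Br)cc(C=O)cc1OC
F10 | step 12 | 1-[4-[5-allyl-2-[5-(1-hydroxyprop-2-en-1-yl)-3-methoxy-2-(methoxymethoxy)phenoxy]-3-methoxyphenoxy]-3-methoxyphenyl]prop-2-en-1-ol (mixture of diastereomers) | C=CCc1cc(Oc2ccc(C(O)C=C)cc2OC)c(Oc2cc(C(O)C=C)cc(OC)c2OCOC)c(OC)c1
F11 | step 12 | bis(methyl carbonate) of F10 (mixture of diastereomers) | C=CCc1cc(Oc2ccc(C(OC(=O)OC)C=C)cc2OC)c(Oc2cc(C(OC(=O)OC)C=C)cc(OC)c2OCOC)c(OC)c1
A1 | alternative 1 | 4-[2-[5-allyl-3-methoxy-2-(methoxymethoxy)phenoxy]-5-formyl-3-methoxyphenoxy]-3-methoxybenzaldehyde (dialdehyde triaryl diether) | O=Cc1ccc(Oc2cc(C=O)cc(OC)c2Oc2cc(CC=C)cc(OC)c2OCOC)c(OC)c1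
A2 | alternative 1 | 4-fluoro-3-hydroxy-5-methoxybenzaldehyde | COc1cc(C=O)cc(O)c1F
A3 | alternative 1 | 5-allyl-3-methoxy-2-(methoxymethoxy)phenol | C=CCc1cc(O)c(OCOC)c(OC)c1
A4 | alternative 2 | 5-allyl-1-(4-allyl-2-methoxyphenoxy)-2-iodo-3-methoxybenzene | C=CCc1ccc(Oc2cc(CC=C)cc(OC)c2I)c(OC)c1
A5 | alternative 2 | 5-allyl-3-methoxy-2-(trimethylsilyl)phenyl trifluoromethanesulfonate | C=CCc1cc(OC)c([Si](C)(C)C)c(OS(=O)(=O)C(F)(F)F)c1
A6 | alternative 2 | 5-allyl-3-methoxybenzyne | C=CCC1=CC#CC(OC)=C1
A7 | alternative 2 | potassium 4-allyl-2-methoxyphenoxide | [K+].[O-]c1ccc(CC=C)cc1OC
A8 | alternative 2 | tridecafluoro-1-iodohexane | FC(F)(F)C(F)(F)C(F)(F)C(F)(F)C(F)(F)C(F)(F)I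
A9 | alternative 3 | methyl 3-bromo-4-[5-allyl-3-methoxy-2-(methoxymethoxy)phenoxy]benzoate | COC(=O)c1ccc(Oc2cc(CC=C)cc(OC)c2OCOC)c(Br)c1
A10 | alternative 3 | methyl 3-bromo-2-oxo-2H-pyran-5-carboxylate | COC(=O)C1=COC(=O)C(Br)=C1
A11 | alternative 3 | 5-allyl-1-(ethynyloxy)-3-methoxy-2-(methoxymethoxy)benzene | C#COc1cc(CC=C)cc(OC)c1OCOC
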